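**Assumption:** 5-methoxyresorcinol, benzaldehyde and 2',6'-dihydroxy-4'-methoxyacetophenone are commercial. If the last is not, it is one selective 4-O-methylation of 2,4,6-trihydroxyacetophenone. The target is the 2,4-trans (2R,4R) flavan with an axial 4-aryl group.

## Retrosynthetic overview
- Disconnect C4–C3' (flavan C4 to the cardamonin ring). This gives a 2R-flavan-4-yl cation (from the flavan-4-ol, with the 7-OH stabilising it as a quinone-methide) and cardamonin as a C-nucleophile. The C2 phenyl directs axial attack at C4, giving 2,4-trans.
- The flavan-4-ol comes from the (2R)-flavanone. That flavanone comes from an organocatalytic asymmetric intramolecular oxa-Michael reaction of a 2'-hydroxychalcone, which sets C2 as the first stereocentre.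
- The chalcone comes from Claisen–Schmidt condensation of the acetophenone. The acetophenone comes from acylation of 2,5-dimethoxyresorcinol, which is built from 5-methoxyresorcinol by directed ortho-metalation and oxygenation.
- Ring order: the aromatic A-ring is made first, then the pyran ring (oxa-Michael), then the C4–aryl bond.

## Route

**Step 1**
Reactants: 1 (5-methoxyresorcinol)
Product: 2 (1,3-bis(methoxymethoxy)-5-methoxybenzene)
Conditions: NaH (2.4 equiv), MOMCl, DMF, 0 °C → rt
Reagents that add atoms: MOMCl, ClCOC
Why: Double MOM protection of both phenols makes two strong chelating directing groups for the next step (Williamson-type O-alkylation).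

**Step 2**
Reactants: 2
Product: 3 (2,6-bis(methoxymethoxy)-4-methoxyphenol)
Conditions: n-BuLi, THF, 0 °C, 1 h; B(OMe)3, −78 °C → rt; then 30% H2O2, 3 M NaOH, 0 °C
Reagents that add atoms: H2O2, OO (supplies the new phenolic O). B(OMe)3, COB(OC)OC, keeps no atoms.
Why: Directed ortho-metalation should occur at C2, the only position flanked by two OMOM groups. Borylation then oxidative (Dakin-type) work-up installs the central oxygen.

**Step 3**
Reactants: 3
Product: 4 (1,3-bis(methoxymethoxy)-2,5-dimethoxybenzene)
Conditions: MeI, K2CO3, DMF, 25 °C
Reagents that add atoms: MeI, CI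
Why: O-Methylation of the hindered phenol by SN2 installs the 8-OMe of the flavan.

**Step 4**
Reactants: 4
Product: 5 (2,5-dimethoxybenzene-1,3-diol)
Conditions: 6 M HCl, MeOH, 50 °C, 2 h, N2; crude used at once
Reagents that add atoms: none
Why: Acid hydrolysis of the MOM acetals gives the C2v-symmetric diol, in which both free ring positions are equivalent.

**Step 5**
Reactants: 5
Product: 6 (1-(2,4-dihydroxy-3,6-dimethoxyphenyl)ethanone)
Conditions: AcOH, BF3·OEt2, 90 °C, 2 h
Reagents that add atoms: acetic acid, CC(=O)O
Why: Hoesch-type Friedel–Crafts C-acylation occurs ortho to a free OH. Because the diol is symmetric, only one regioisomer forms.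

**Step 6**
Reactants: 6, 7 (benzaldehyde)
Product: 8 ((E)-2',4'-dihydroxy-3',6'-dimethoxychalcone)
Conditions: 50% aq. KOH, EtOH, 25 °C, 48 h; quench with cold dilute HCl to pH 5
Reagents that add atoms: none (benzaldehyde is reactant 7)
Why: Claisen–Schmidt aldol condensation gives the E-enone.

**Step 7**
Reactants: 8
Product: 9 ((2R)-7-hydroxy-5,8-dimethoxyflavanone)
Conditions: 9-amino-9-deoxy-epi-quinidine (20 mol%), TFA (40 mol%), PhMe, 40 °C, 48 h (pseudo-enantiomeric quinine-derived amine if 2S is obtained)
Reagents that add atoms: none
Why: Primary-amine iminium activation of the enone plus phenol H-bond direction gives an enantioselective intramolecular oxa-Michael reaction. The catalyst sets C2 (R), the first stereocentre.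

**Step 8**
Reactants: 9
Product: 10 ((2R)-5,8-dimethoxy-2-phenylchroman-4,7-diol, C4 epimers)
Conditions: NaBH4 (1.5 equiv), EtOH/THF 1:1, −10 °C, 1 h; quench with pH 7 buffer
Reagents that add atoms: none (hydride only)
Why: Chemoselective ketone reduction. The C4 epimers converge through the same cation in step 10, and the low temperature avoids base-mediated retro-oxa-Michael racemisation of C2.

**Step 9**
Reactants: 11 (2',6'-dihydroxy-4'-methoxyacetophenone), 7 (benzaldehyde)
Product: 12 (cardamonin, (E)-2',6'-dihydroxy-4'-methoxychalcone)
Conditions: 50% aq. KOH, EtOH, 25 °C, 48 h; acidify to pH 5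
Reagents that add atoms: none
Why: Claisen–Schmidt condensation. C3' and C5' of cardamonin are equivalent, so the later C-alkylation has no regiochemical ambiguity.

**Step 10**
Reactants: 10, 12
Product: 13 (target)
Conditions: (PhO)2P(O)OH (10 mol%), HFIP/CH2Cl2 1:9, 4 Å MS, 0 → 25 °C, 12 h. Add 10 by syringe pump over 4 h to 12 (3 equiv), protected from light.
Reagents that add atoms: none
Why: Dehydrative Friedel–Crafts arylation at C3' of cardamonin. C2 is untouched, and the new C4 centre forms by axial attack anti to the equatorial 2-Ph, which gives 2,4-trans with the 4-aryl axial, as favoured by peri strain with 5-OMe.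
Proposed new method: Acid ionises the C4–OH of the 7-hydroxyflavan-4-ol, assisted by 7-OH, 5-OMe and O1, to give a delocalised flavan-4-yl/p-quinone-methide cation. The mild acid and HFIP are chosen to avoid cyclising cardamonin to pinostrobin. The strongly nucleophilic C3' (para to 6'-OH, ortho to 2'-OH) then attacks the cation axially, transferring chirality from C2 to C4 by 1,3-induction. The closest known chemistry is the acid-mediated coupling of flavan-4-ols with phloroglucinol nucleophiles in proanthocyanidin chemistry, and phosphoric-acid-catalysed dehydrative Friedel–Crafts of benzylic alcohols and p-quinone methides. It has not been shown with a 2,6-dihydroxyaryl enone (chalcone) nucleophile, nor with 7-hydroxyflavan-4-ols without a C3 substituent.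

## Compound list
1 | 5-methoxyresorcinol | COc1cc(O)cc(O)c1 | starting material
2 | 1,3-bis(methoxymethoxy)-5-methoxybenzene | COCOc1cc(OC)cc(OCOC)c1 | intermediate
3 | 2,6-bis(methoxymethoxy)-4-methoxyphenol | COCOc1cc(OC)cc(OCOC)c1O | intermediate
4 | 1,3-bis(methoxymethoxy)-2,5-dimethoxybenzene | COCOc1cc(OC)cc(OCOC)c1OC | intermediate
5 | 2,5-dimethoxybenzene-1,3-diol | COc1cc(O)c(OC)c(O)c1 | intermediate
6 | 1-(2,4-dihydroxy-3,6-dimethoxyphenyl)ethanone | CC(=O)c1c(OC)cc(O)c(OC)c1O | intermediate
7 | benzaldehyde | O=Cc1ccccc1 | starting material
8 | (E)-2',4'-dihydroxy-3',6'-dimethoxychalcone | O=C(/C=C/c1ccccc1)c1c(OC)cc(O)c(OC)c1O | intermediate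
9 | (2R)-7-hydroxy-5,8-dimethoxyflavanone | O=C1C[C@H](c2ccccc2)Oc2c(OC)c(O)cc(OC)c21 | intermediate
10 | (2R)-5,8-dimethoxy-2-phenylchroman-4,7-diol (C4 epimers) | OC1C[C@H](c2ccccc2)Oc2c(OC)c(O)cc(OC)c21 | intermediate
11 | 2',6'-dihydroxy-4'-methoxyacetophenone | CC(=O)c1c(O)cc(OC)cc1O | starting material
12 | cardamonin | O=C(/C=C/c1ccccc1)c1c(O)cc(OC)cc1O | intermediate
13 | target | COc1cc(O)c(C(=O)/C=C/c2ccccc2)c(O)c1[C@H]1C[C@H](c2ccccc2)Oc2c(OC)c(O)cc(OC)c21 | target

## Totals
- Total steps: 10.
- Longest linear sequence: 9 (steps 1–8 and 10).

## Three steps most likely to fail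
1. **Step 10 (proposed new coupling).** Risks are self-condensation of the electron-rich flavan-4-ol, cyclisation of cardamonin, and poor trans selectivity.
   - Fallback: use the non-Michael-acceptor nucleophile 11 in a standard acid-mediated flavan-4-ol/phloroglucinol-type coupling. Then install the cinnamoyl group last by Claisen–Schmidt condensation with benzaldehyde (KOH, EtOH).
2. **Step 2 (directed ortho-metalation).** Lithiation may not be selective for C2 over C4/C6.
   - Fallback: make 5 through a Dakin route. Start from 2,4,6-trihydroxybenzaldehyde, do selective 4-O-methylation, then O-benzylation. Carry out Baeyer–Villiger/Dakin oxidation (mCPBA) and hydrolysis, methylate the central phenol, and remove the benzyl groups by hydrogenolysis (H2, Pd/C).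
3. **Step 7 (organocatalytic oxa-Michael).** Enantioselectivity may be modest, or the reaction may be reversible.
   - Fallback: cyclise chalcone 8 to racemic flavanone with base (NaOAc, EtOH, reflux) and resolve (2R)-9 by preparative chiral-stationary-phase HPLC.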